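The flavone carries at C3 the benzo ring of the flavanone (its C6), which makes the chromone (rings A and C) together with that ring an isoflavone. The route therefore disconnects the flavone C3–C4 bond. In a single flask, BF3·OEt2 triggers a 1,2-shift of the ring A aroyl group in a chalcone epoxide to the benzylic carbon bearing the 2,4,6-trioxygenated ring, and methanolic HCl then cleaves the MOM ethers and closes ring C through O1–C2. The precursor is a racemic trans epoxide reached by Claisen–Schmidt condensation and peroxide epoxidation. C2 arylation by zincation and Negishi coupling, Mitsunobu etherification with an (S)-hydroxy ester and Friedel–Crafts closure then complete the (R)-flavanone.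

Key step: step 7

Assumption: the target string defines only C2 of the flavanone, which is (R); the axis between flavone C3 and flavanone C6 is treated as stereochemically undefined.

Design remarks: ring A of the ketone carries one benzyl and one MOM ether, so the key step leaves a benzyl ether at O5 and only the MOM-bearing oxygen can close ring C. The phenol of the flavanone B ring is carried as a benzyl carbonate; this electron-poor group should keep the benzylic C–O bond from ionising in the Mitsunobu and acid steps, and it is lost in the final hydrogenolysis.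

Step 1
Reactants: 1 1-(2,6-dihydroxy-4-methoxyphenyl)ethanone
Product: 2 1-[2-(benzyloxy)-6-hydroxy-4-methoxyphenyl]ethanone
Conditions: BnBr (1.05 equiv), K2CO3 (1.1 equiv), acetone, reflux
Reagents that add atoms: benzyl bromide, BrCc1ccccc1
Why: Williamson etherification that should stop at the monoether, because the remaining phenol is held in a hydrogen bond to the ketone and is far less nucleophilic than the first.

Step 2
Reactants: 2 1-[2-(benzyloxy)-6-hydroxy-4-methoxyphenyl]ethanone
Product: 3 1-[2-(benzyloxy)-4-methoxy-6-(methoxymethoxy)phenyl]ethanone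
Conditions: NaH (1.05 equiv), MOMCl, DMF, 0 °C to rt
Reagents that add atoms: chloromethyl methyl ether, COCCl
Why: O-alkylation of the phenoxide (Williamson-type acetal formation); full deprotonation with NaH overcomes the chelation of this phenol, and the small excess of base leaves the methyl ketone untouched.

Step 3
Reactants: 4 2,4,6-trihydroxybenzaldehyde
Product: 5 2,6-dihydroxy-4-(methoxymethoxy)benzaldehyde
Conditions: MOMCl (1.0 equiv), iPr2NEt (1.1 equiv), THF, 0 °C
Reagents that add atoms: chloromethyl methyl ether, COCCl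
Why: regioselective O-alkylation; the 4-OH is the most acidic phenol (para to the formyl group) and the only one that is neither hindered nor hydrogen-bonded to the aldehyde, so one equivalent of electrophile should react there.

Step 4
Reactants: 5 2,6-dihydroxy-4-(methoxymethoxy)benzaldehyde
Product: 6 2,6-bis(benzyloxy)-4-(methoxymethoxy)benzaldehyde
Conditions: BnBr (2.4 equiv), K2CO3, DMF, 60 °C
Reagents that add atoms: benzyl bromide, BrCc1ccccc1
Why: Williamson etherification of both ortho phenols under forcing conditions; the aldehyde has no α-hydrogen and the MOM acetal is stable to carbonate base.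

Step 5
Reactants: 3 1-[2-(benzyloxy)-4-methoxy-6-(methoxymethoxy)phenyl]ethanone, 6 2,6-bis(benzyloxy)-4-(methoxymethoxy)benzaldehyde
Product: 7 (2E)-1-[2-(benzyloxy)-4-methoxy-6-(methoxymethoxy)phenyl]-3-[2,6-bis(benzyloxy)-4-(methoxymethoxy)phenyl]prop-2-en-1-one
Conditions: KOH (50% aq), EtOH/THF, rt to 50 °C
Reagents that add atoms: none
Why: Claisen–Schmidt condensation; the methyl ketone is the only enolisable partner and the aldehyde the only electrophile, E1cB loss of water gives the conjugated E-enone, and all ethers are stable to base.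

Step 6
Reactants: 7 (2E)-1-[2-(benzyloxy)-4-methoxy-6-(methoxymethoxy)phenyl]-3-[2,6-bis(benzyloxy)-4-(methoxymethoxy)phenyl]prop-2-en-1-one
Product: 8 rac-[2-(benzyloxy)-4-methoxy-6-(methoxymethoxy)phenyl]{(2S,3R)-3-[2,6-bis(benzyloxy)-4-(methoxymethoxy)phenyl]oxiran-2-yl}methanone (racemic trans epoxide, one enantiomer drawn)
Conditions: 30% H2O2, 2 M NaOH, MeOH/THF, 0 °C to rt; extractive work-up without silica gel, used crude
Reagents that add atoms: hydrogen peroxide, OO
Why: Weitz–Scheffer nucleophilic epoxidation; conjugate addition of hydroperoxide and closure of the enolate on oxygen should give the trans epoxide from the E-enone as a racemate, the enone staying electrophilic because the twisted ring A carbonyl is not conjugated with its arene.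

Step 7
Reactants: 8 racemic trans epoxide
Product: 11 5-(benzyloxy)-3-[2,6-bis(benzyloxy)-4-hydroxyphenyl]-7-methoxy-4H-chromen-4-one, via formyl deoxybenzoin 9 (not isolated), via 2-hydroxyisoflavanone 10 (not isolated)
Conditions: BF3·OEt2 (2 equiv), CH2Cl2, −20 to 0 °C; then MeOH, conc. HCl, 50 °C
Reagents that add atoms: none
Why: BF3 binds the epoxide oxygen and the C–O bond at the carbon bearing the 2,6-bis(benzyloxy)-4-(methoxymethoxy)phenyl ring ionises, the charge being spread over three ring oxygens; the ring A aroyl group then shifts from the adjacent carbon, which becomes the formyl carbon, and this shift forms the flavone C3–C4 bond. The closest known reaction type is the Lewis acid-mediated rearrangement of chalcone epoxides to α-formyl deoxybenzoins by 1,2-acyl migration (a Meinwald-type rearrangement), followed by acid cyclodehydration to isoflavones. After methanolic HCl has removed the MOM groups, ring C closes by 6-exo-trig addition of the freed ring A phenol to the formyl carbon (O1–C2) and the hemiacetal 10 loses water. No stereocentre is created, because both epoxide carbons end as trigonal centres of the chromone. The step needs aroyl migration to win over hydride migration and over capture of the cation by a ring A oxygen, and this should be secured by the fully localised trioxybenzylic cation, by the push of the boron-bound oxygen at the migration origin, and by both ring A ortho oxygens still being capped (benzyl, MOM) while BF3 acts at low temperature. Since only the MOM-bearing ring A oxygen is freed, it alone can close ring C, which places the benzyl ether at O5 and liberates the para phenol of the trioxygenated ring for later use.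

Step 8
Reactants: 11 5-(benzyloxy)-3-[2,6-bis(benzyloxy)-4-hydroxyphenyl]-7-methoxy-4H-chromen-4-one
Product: 12 5-(benzyloxy)-3-{2,6-bis(benzyloxy)-4-[(triisopropylsilyl)oxy]phenyl}-7-methoxy-4H-chromen-4-one
Conditions: TIPSCl, imidazole, DMF, rt
Reagents that add atoms: triisopropylsilyl chloride, CC(C)[Si](Cl)(C(C)C)C(C)C
Why: silylation of the one free, unhindered phenol removes its acidic proton before the amide base is used, and the bulky silyl ether should resist that base and the coupling.

Step 9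
Reactants: 12 5-(benzyloxy)-3-{2,6-bis(benzyloxy)-4-[(triisopropylsilyl)oxy]phenyl}-7-methoxy-4H-chromen-4-one, 13 4-iodoanisole
Product: 15 5-(benzyloxy)-3-{2,6-bis(benzyloxy)-4-[(triisopropylsilyl)oxy]phenyl}-7-methoxy-2-(4-methoxyphenyl)-4H-chromen-4-one, via chromon-2-ylzinc chloride 14 (not isolated)
Conditions: TMPZnCl·LiCl (1.5 equiv; TMP = 2,2,6,6-tetramethylpiperidide), THF, 25 °C; then 13, Pd(OAc)2 (3 mol %), SPhos (6 mol %), 50 °C
Reagents that add atoms: none
Why: deprotonative zincation at C2, the only acidic vinylic C–H (bonded to O1 and vinylogous to the C4 carbonyl), should give a zinc reagent that does not ring-open, and Negishi cross-coupling with the aryl iodide then forms the C2–aryl bond, a sequence established for chromones.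

Step 10
Reactants: 15 5-(benzyloxy)-3-{2,6-bis(benzyloxy)-4-[(triisopropylsilyl)oxy]phenyl}-7-methoxy-2-(4-methoxyphenyl)-4H-chromen-4-one
Product: 16 5-(benzyloxy)-3-[2,6-bis(benzyloxy)-4-hydroxyphenyl]-7-methoxy-2-(4-methoxyphenyl)-4H-chromen-4-one
Conditions: TBAF, AcOH, THF, 0 °C
Reagents that add atoms: none
Why: fluoride cleaves the aryl silyl ether; acetic acid buffers the phenoxide, and the benzyl and methyl ethers are inert.

Step 11
Reactants: 17 4-hydroxybenzoic acid
Product: 18 4-{[(benzyloxy)carbonyl]oxy}benzoic acid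
Conditions: CbzCl, aq. NaOH, 0 °C; then HCl
Reagents that add atoms: benzyl chloroformate, O=C(Cl)OCc1ccccc1
Why: Schotten–Baumann acylation of the phenoxide; any mixed anhydride formed at the carboxylate is hydrolysed in the aqueous base and the acid is recovered on acidification.

Step 12
Reactants: 18 4-{[(benzyloxy)carbonyl]oxy}benzoic acid
Product: 21 tert-butyl 3-(4-{[(benzyloxy)carbonyl]oxy}phenyl)-3-oxopropanoate, via acid chloride 19 (not isolated), via acylmalonic half ester 20 (not isolated)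
Conditions: (COCl)2, DMF (cat.), CH2Cl2, rt; evaporate; then KO2CCH2CO2tBu, MgCl2, Et3N, MeCN, 0 °C to rt; 1 M HCl
Reagents that add atoms: potassium 3-tert-butoxy-3-oxopropanoate, CC(C)(C)OC(=O)CC(=O)[O-].[K+]
Why: C-acylation of the magnesium enolate of the malonate half ester by the acid chloride, then decarboxylation on acidification (malonate half-ester route to β-keto esters); the soft enolate should react at the acid chloride and not at the aryl carbonate.

Step 13
Reactants: 21 tert-butyl 3-(4-{[(benzyloxy)carbonyl]oxy}phenyl)-3-oxopropanoate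
Product: 22 tert-butyl (3S)-3-(4-{[(benzyloxy)carbonyl]oxy}phenyl)-3-hydroxypropanoate
Conditions: RuCl[(S,S)-TsDPEN](p-cymene) (1 mol %), HCO2H/Et3N (5:2), CH2Cl2, rt
Reagents that add atoms: none
Why: Noyori–Ikariya asymmetric transfer hydrogenation of the aryl ketone; the (S,S)-ligand directs hydride to the face that, by the model established for aryl alkyl ketones, gives the (S)-carbinol, and neither the ester nor the carbonate is reduced.

Step 14
Reactants: 16 5-(benzyloxy)-3-[2,6-bis(benzyloxy)-4-hydroxyphenyl]-7-methoxy-2-(4-methoxyphenyl)-4H-chromen-4-one, 22 tert-butyl (3S)-3-(4-{[(benzyloxy)carbonyl]oxy}phenyl)-3-hydroxypropanoate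
Product: 23 tert-butyl (3R)-3-(4-{[(benzyloxy)carbonyl]oxy}phenyl)-3-{3,5-bis(benzyloxy)-4-[5-(benzyloxy)-7-methoxy-2-(4-methoxyphenyl)-4-oxo-4H-chromen-3-yl]phenoxy}propanoate
Conditions: PPh3, DIAD, toluene, 0 °C to rt
Reagents that add atoms: none
Why: Mitsunobu etherification; the phenoxide of 16 displaces the alkoxyphosphonium ion by SN2 with inversion, turning the (S)-carbinol into the (R)-aryl ether that becomes C2 of the flavanone, and the electron-poor carbonate on the aryl ring disfavours an ionisation pathway.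

Step 15
Reactants: 23 tert-butyl (3R)-3-(4-{[(benzyloxy)carbonyl]oxy}phenyl)-3-{3,5-bis(benzyloxy)-4-[5-(benzyloxy)-7-methoxy-2-(4-methoxyphenyl)-4-oxo-4H-chromen-3-yl]phenoxy}propanoate
Product: 26 benzyl 4-{(2R)-5,7-bis(benzyloxy)-6-[5-(benzyloxy)-7-methoxy-2-(4-methoxyphenyl)-4-oxo-4H-chromen-3-yl]-4-oxo-3,4-dihydro-2H-chromen-2-yl}phenyl carbonate, via carboxylic acid 24 (not isolated), via mixed trifluoroacetic anhydride 25 (not isolated)
Conditions: TFA/CH2Cl2 (1:4), 0 °C to rt; evaporate; TFAA, CH2Cl2, 0 °C to rt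
Reagents that add atoms: none
Why: acidolysis of the tert-butyl ester, then intramolecular Friedel–Crafts acylation through the mixed anhydride at the electron-rich position ortho to the new ether oxygen (the two such positions are equivalent) closes the six-membered ketone ring; no bond to the stereocentre is broken, the carbonate-deactivated benzylic ether should not ionise, and every free ring position is flanked by two alkoxy groups, which hinders tert-butylation.

Step 16
Reactants: 26 benzyl 4-{(2R)-5,7-bis(benzyloxy)-6-[5-(benzyloxy)-7-methoxy-2-(4-methoxyphenyl)-4-oxo-4H-chromen-3-yl]-4-oxo-3,4-dihydro-2H-chromen-2-yl}phenyl carbonate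
Product: 27 (2R)-5,7-dihydroxy-6-[5-hydroxy-7-methoxy-2-(4-methoxyphenyl)-4-oxo-4H-chromen-3-yl]-2-(4-hydroxyphenyl)-2,3-dihydro-4H-chromen-4-one
Conditions: H2 (1 atm), 10% Pd/C, EtOAc/MeOH, rt, stopped on consumption of 26
Reagents that add atoms: none
Why: hydrogenolysis should cleave the three benzyl ethers and the benzyl carbonate (which loses CO2 to give the phenol) under neutral conditions that avoid acid- or base-induced opening of the flavanone to the chalcone, so C2 stays (R).

Compound list
1 | 1-(2,6-dihydroxy-4-methoxyphenyl)ethanone | CC(=O)c1c(O)cc(OC)cc1O | starting material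
2 | 1-[2-(benzyloxy)-6-hydroxy-4-methoxyphenyl]ethanone | CC(=O)c1c(O)cc(OC)cc1OCc1ccccc1 | intermediate
3 | 1-[2-(benzyloxy)-4-methoxy-6-(methoxymethoxy)phenyl]ethanone | CC(=O)c1c(OCOC)cc(OC)cc1OCc1ccccc1 | intermediate
4 | 2,4,6-trihydroxybenzaldehyde | O=Cc1c(O)cc(O)cc1O | starting material
5 | 2,6-dihydroxy-4-(methoxymethoxy)benzaldehyde | O=Cc1c(O)cc(OCOC)cc1O | intermediate
6 | 2,6-bis(benzyloxy)-4-(methoxymethoxy)benzaldehyde | O=Cc1c(OCc2ccccc2)cc(OCOC)cc1OCc1ccccc1 | intermediate
7 | (2E)-1-[2-(benzyloxy)-4-methoxy-6-(methoxymethoxy)phenyl]-3-[2,6-bis(benzyloxy)-4-(methoxymethoxy)phenyl]prop-2-en-1-one | COCOc1cc(OC)cc(OCc2ccccc2)c1C(=O)/C=C/c1c(OCc2ccccc2)cc(OCOC)cc1OCc1ccccc1 | intermediate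
8 | rac-[2-(benzyloxy)-4-methoxy-6-(methoxymethoxy)phenyl]{(2S,3R)-3-[2,6-bis(benzyloxy)-4-(methoxymethoxy)phenyl]oxiran-2-yl}methanone (racemic trans epoxide, one enantiomer drawn) | COCOc1cc(OC)cc(OCc2ccccc2)c1C(=O)[C@H]1O[C@@H]1c1c(OCc2ccccc2)cc(OCOC)cc1OCc1ccccc1 | intermediate
9 | 2-[2,6-bis(benzyloxy)-4-(methoxymethoxy)phenyl]-3-[2-(benzyloxy)-4-methoxy-6-(methoxymethoxy)phenyl]-3-oxopropanal (racemic, enolisable) | COCOc1cc(OC)cc(OCc2ccccc2)c1C(=O)C(C=O)c1c(OCc2ccccc2)cc(OCOC)cc1OCc1ccccc1 | intermediate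
10 | 5-(benzyloxy)-3-[2,6-bis(benzyloxy)-4-hydroxyphenyl]-2-hydroxy-7-methoxy-2,3-dihydro-4H-chromen-4-one (hemiacetal, mixture of stereoisomers) | COc1cc(OCc2ccccc2)c2C(=O)C(c3c(OCc4ccccc4)cc(O)cc3OCc3ccccc3)C(O)Oc2c1 | intermediate
11 | 5-(benzyloxy)-3-[2,6-bis(benzyloxy)-4-hydroxyphenyl]-7-methoxy-4H-chromen-4-one | COc1cc(OCc2ccccc2)c2c(=O)c(-c3c(OCc4ccccc4)cc(O)cc3OCc3ccccc3)coc2c1 | intermediate
12 | 5-(benzyloxy)-3-{2,6-bis(benzyloxy)-4-[(triisopropylsilyl)oxy]phenyl}-7-methoxy-4H-chromen-4-one | COc1cc(OCc2ccccc2)c2c(=O)c(-c3c(OCc4ccccc4)cc(O[Si](C(C)C)(C(C)C)C(C)C)cc3OCc3ccccc3)coc2c1 | intermediate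
13 | 4-iodoanisole | COc1ccc(I)cc1 | starting material
14 | {5-(benzyloxy)-3-[2,6-bis(benzyloxy)-4-(triisopropylsilyloxy)phenyl]-7-methoxy-4-oxo-4H-chromen-2-yl}zinc chloride (LiCl complex) | COc1cc(OCc2ccccc2)c2c(=O)c(-c3c(OCc4ccccc4)cc(O[Si](C(C)C)(C(C)C)C(C)C)cc3OCc3ccccc3)c([Zn]Cl)oc2c1 | intermediate
15 | 5-(benzyloxy)-3-{2,6-bis(benzyloxy)-4-[(triisopropylsilyl)oxy]phenyl}-7-methoxy-2-(4-methoxyphenyl)-4H-chromen-4-one | COc1ccc(-c2oc3cc(OC)cc(OCc4ccccc4)c3c(=O)c2-c2c(OCc3ccccc3)cc(O[Si](C(C)C)(C(C)C)C(C)C)cc2OCc2ccccc2)cc1 | intermediate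
16 | 5-(benzyloxy)-3-[2,6-bis(benzyloxy)-4-hydroxyphenyl]-7-methoxy-2-(4-methoxyphenyl)-4H-chromen-4-one | COc1ccc(-c2oc3cc(OC)cc(OCc4ccccc4)c3c(=O)c2-c2c(OCc3ccccc3)cc(O)cc2OCc2ccccc2)cc1 | intermediate
17 | 4-hydroxybenzoic acid | O=C(O)c1ccc(O)cc1 | starting material
18 | 4-{[(benzyloxy)carbonyl]oxy}benzoic acid | O=C(O)c1ccc(OC(=O)OCc2ccccc2)cc1 | intermediate
19 | 4-{[(benzyloxy)carbonyl]oxy}benzoyl chloride | O=C(Cl)c1ccc(OC(=O)OCc2ccccc2)cc1 | intermediate
20 | 2-(4-{[(benzyloxy)carbonyl]oxy}benzoyl)-3-tert-butoxy-3-oxopropanoic acid | CC(C)(C)OC(=O)C(C(=O)O)C(=O)c1ccc(OC(=O)OCc2ccccc2)cc1 | intermediate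
21 | tert-butyl 3-(4-{[(benzyloxy)carbonyl]oxy}phenyl)-3-oxopropanoate | CC(C)(C)OC(=O)CC(=O)c1ccc(OC(=O)OCc2ccccc2)cc1 | intermediate
22 | tert-butyl (3S)-3-(4-{[(benzyloxy)carbonyl]oxy}phenyl)-3-hydroxypropanoate | CC(C)(C)OC(=O)C[C@H](O)c1ccc(OC(=O)OCc2ccccc2)cc1 | intermediate
23 | tert-butyl (3R)-3-(4-{[(benzyloxy)carbonyl]oxy}phenyl)-3-{3,5-bis(benzyloxy)-4-[5-(benzyloxy)-7-methoxy-2-(4-methoxyphenyl)-4-oxo-4H-chromen-3-yl]phenoxy}propanoate | COc1ccc(-c2oc3cc(OC)cc(OCc4ccccc4)c3c(=O)c2-c2c(OCc3ccccc3)cc(O[C@H](CC(=O)OC(C)(C)C)c3ccc(OC(=O)OCc4ccccc4)cc3)cc2OCc2ccccc2)cc1 | intermediate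
24 | (3R)-3-(4-{[(benzyloxy)carbonyl]oxy}phenyl)-3-{3,5-bis(benzyloxy)-4-[5-(benzyloxy)-7-methoxy-2-(4-methoxyphenyl)-4-oxo-4H-chromen-3-yl]phenoxy}propanoic acid | COc1ccc(-c2oc3cc(OC)cc(OCc4ccccc4)c3c(=O)c2-c2c(OCc3ccccc3)cc(O[C@H](CC(=O)O)c3ccc(OC(=O)OCc4ccccc4)cc3)cc2OCc2ccccc2)cc1 | intermediate
25 | mixed anhydride of acid 24 with trifluoroacetic acid | COc1ccc(-c2oc3cc(OC)cc(OCc4ccccc4)c3c(=O)c2-c2c(OCc3ccccc3)cc(O[C@H](CC(=O)OC(=O)C(F)(F)F)c3ccc(OC(=O)OCc4ccccc4)cc3)cc2OCc2ccccc2)cc1 | intermediate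
26 | benzyl 4-{(2R)-5,7-bis(benzyloxy)-6-[5-(benzyloxy)-7-methoxy-2-(4-methoxyphenyl)-4-oxo-4H-chromen-3-yl]-4-oxo-3,4-dihydro-2H-chromen-2-yl}phenyl carbonate | COc1ccc(-c2oc3cc(OC)cc(OCc4ccccc4)c3c(=O)c2-c2c(OCc3ccccc3)cc3c(c2OCc2ccccc2)C(=O)C[C@H](c2ccc(OC(=O)OCc4ccccc4)cc2)O3)cc1 | intermediate
27 | (2R)-5,7-dihydroxy-6-[5-hydroxy-7-methoxy-2-(4-methoxyphenyl)-4-oxo-4H-chromen-3-yl]-2-(4-hydroxyphenyl)-2,3-dihydro-4H-chromen-4-one | COc1ccc(-c2oc3cc(OC)cc(O)c3c(=O)c2-c2c(O)cc3c(c2O)C(=O)C[C@H](c2ccc(O)cc2)O3)cc1 | target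

Total step count: 16 steps.
Longest linear sequence: 11 steps (steps 1, 2, 5, 6, 7, 8, 9, 10, 14, 15, 16, counted from 1; the branch from 4 through steps 3 and 4 is equally long).

Steps most likely to fail

1. Step 7. The ring A MOM group may be lost early under the Lewis acid, so that this oxygen traps the benzylic cation and a 3-hydroxyflavanone-type ring closes in place of the aroyl shift. The very labile epoxide may also solvolyse before it rearranges, or the formyl group of 9 may be lost in acidic methanol. The fallback reaches the same isoflavone by the complementary oxidative 1,2-aryl shift; it sets out from chalcone 7 and needs no epoxide. Treatment of 7 with PhI(OAc)2 and p-TsOH in trimethyl orthoformate/methanol should move the trioxygenated aryl ring from the β- to the α-carbon and give the keto acetal 1-[2-(benzyloxy)-4-methoxy-6-(methoxymethoxy)phenyl]-2-[2,6-bis(benzyloxy)-4-(methoxymethoxy)phenyl]-3,3-dimethoxypropan-1-one F1. Warming F1 in methanolic HCl should remove both MOM groups and close ring C on the unmasked aldehyde, which comes back to the route at 11.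

2. Step 9. Metalation of the crowded C2–H may be incomplete, or transmetalation and reductive elimination next to the 2,6-disubstituted C3 aryl ring may be slow, so that protonation on work-up returns 12. The fallback sets out from 12 and forms the C2–aryl bond by conjugate addition in place of cross-coupling. Addition of commercial 4-methoxyphenylmagnesium bromide with catalytic CuBr·SMe2 in THF at −40 °C, then an NH4Cl quench, should give 5-(benzyloxy)-3-{2,6-bis(benzyloxy)-4-[(triisopropylsilyl)oxy]phenyl}-7-methoxy-2-(4-methoxyphenyl)chroman-4-one F2 as a mixture of racemic diastereomers. Dehydrogenation of F2 with DDQ in hot dioxane should restore the C2=C3 bond and comes back to the route at 15.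

3. Step 14. β-Elimination of the activated hydroxy ester to the cinnamate may outpace substitution, or partial ionisation may erode the inversion. The fallback sets out from 16 and replaces the ester by an allyl group as a masked carboxymethyl unit, which has no acidifying carbonyl next to the carbinol. Commercial 4-hydroxybenzaldehyde and benzyl chloroformate (Et3N, CH2Cl2) should give benzyl 4-formylphenyl carbonate F3. Brown allylation of F3 with (−)-Ipc2B(allyl) (Et2O, −78 °C, ethanolamine work-up) should give benzyl 4-[(1S)-1-hydroxybut-3-en-1-yl]phenyl carbonate F4. Mitsunobu coupling of F4 with 16 (PPh3, DIAD) should give, with inversion, benzyl 4-[(1R)-1-{3,5-bis(benzyloxy)-4-[5-(benzyloxy)-7-methoxy-2-(4-methoxyphenyl)-4-oxo-4H-chromen-3-yl]phenoxy}but-3-en-1-yl]phenyl carbonate F5. Dihydroxylation of the terminal alkene (catalytic OsO4, NMO) should give the diol benzyl 4-[(1R)-1-{3,5-bis(benzyloxy)-4-[5-(benzyloxy)-7-methoxy-2-(4-methoxyphenyl)-4-oxo-4H-chromen-3-yl]phenoxy}-3,4-dihydroxybutyl]phenyl carbonate F6. Cleavage of F6 with NaIO4 should give the aldehyde benzyl 4-[(1R)-1-{3,5-bis(benzyloxy)-4-[5-(benzyloxy)-7-methoxy-2-(4-methoxyphenyl)-4-oxo-4H-chromen-3-yl]phenoxy}-3-oxopropyl]phenyl carbonate F7. Pinnick oxidation of F7 (NaClO2, NaH2PO4, 2-methyl-2-butene) should give acid 24, where the route is rejoined at the TFAA stage of step 15.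

Further compounds
F1 | step 7 | 1-[2-(benzyloxy)-4-methoxy-6-(methoxymethoxy)phenyl]-2-[2,6-bis(benzyloxy)-4-(methoxymethoxy)phenyl]-3,3-dimethoxypropan-1-one | COCOc1cc(OC)cc(OCc2ccccc2)c1C(=O)C(C(OC)OC)c1c(OCc2ccccc2)cc(OCOC)cc1OCc1ccccc1
F2 | step 9 | 5-(benzyloxy)-3-{2,6-bis(benzyloxy)-4-[(triisopropylsilyl)oxy]phenyl}-7-methoxy-2-(4-methoxyphenyl)chroman-4-one (mixture of racemic diastereomers) | COc1ccc(C2Oc3cc(OC)cc(OCc4ccccc4)c3C(=O)C2c2c(OCc3ccccc3)cc(O[Si](C(C)C)(C(C)C)C(C)C)cc2OCc2ccccc2)cc1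
F3 | step 14 | benzyl 4-formylphenyl carbonate | O=Cc1ccc(OC(=O)OCc2ccccc2)cc1
F4 | step 14 | benzyl 4-[(1S)-1-hydroxybut-3-en-1-yl]phenyl carbonate | C=CC[C@H](O)c1ccc(OC(=O)OCc2ccccc2)cc1
F5 | step 14 | benzyl 4-[(1R)-1-{3,5-bis(benzyloxy)-4-[5-(benzyloxy)-7-methoxy-2-(4-methoxyphenyl)-4-oxo-4H-chromen-3-yl]phenoxy}but-3-en-1-yl]phenyl carbonate | COc1ccc(-c2oc3cc(OC)cc(OCc4ccccc4)c3c(=O)c2-c2c(OCc3ccccc3)cc(O[C@H](CC=C)c3ccc(OC(=O)OCc4ccccc4)cc3)cc2OCc2ccccc2)cc1
F6 | step 14 | benzyl 4-[(1R)-1-{3,5-bis(benzyloxy)-4-[5-(benzyloxy)-7-methoxy-2-(4-methoxyphenyl)-4-oxo-4H-chromen-3-yl]phenoxy}-3,4-dihydroxybutyl]phenyl carbonate (epimers at the new carbinol) | COc1ccc(-c2oc3cc(OC)cc(OCc4ccccc4)c3c(=O)c2-c2c(OCc3ccccc3)cc(O[C@H](CC(O)CO)c3ccc(OC(=O)OCc4ccccc4)cc3)cc2OCc2ccccc2)cc1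
F7 | step 14 | benzyl 4-[(1R)-1-{3,5-bis(benzyloxy)-4-[5-(benzyloxy)-7-methoxy-2-(4-methoxyphenyl)-4-oxo-4H-chromen-3-yl]phenoxy}-3-oxopropyl]phenyl carbonate | COc1ccc(-c2oc3cc(OC)cc(OCc4ccccc4)c3c(=O)c2-c2c(OCc3ccccc3)cc(O[C@H](CC=O)c3ccc(OC(=O)OCc4ccccc4)cc3)cc2OCc2ccccc2)cc1
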